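The C14–CHO bond and the C14=C15 geometry are made from a C14≡C15 alkyne. Because the enal is homoallylic to the C17 oxygen, a hydrosilane tethered to O17 adds with carbon monoxide across the alkyne: silicon goes to C15, the formyl group to C14, syn, closing a temporary five-membered oxasilolane (O17–Si–C15–C16–C17). The precursor is the O17-diisopropylsilyl ether of a syn-aldol-derived (17R,18S)-diallyl succinate bearing the homofarnesyl alkyne; allyl esters are used because the polyene, the enal and the C18–H/C17–O pair rule out acidic or basic unmasking. Silicon is later removed at the dicarboxylate stage and the C19–C21 anhydride ring is closed under a silyl ether.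

Key step: step 9

Remark: a free O17–H beside a primary C20 ester or acid is assumed to lactonise easily, so such species are kept as carboxylate salts or silylated at once; atom numbers follow the target chain (C14=C15 enal, C17 carbinol, C18 ring CH, C19 ring CH2, C20 and C21 carbonyls).

Step 1
Reactants: 1 (2E,6E)-farnesyl bromide; 2 1-(trimethylsilyl)propyne
Product: 4 trimethyl[(5E,9E)-6,10,14-trimethylpentadeca-5,9,13-trien-1-yn-1-yl]silane, via lithiated silylpropyne 3 (not isolated)
Conditions: 2, n-BuLi, THF, −20 °C; then 1, −78 °C → rt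
Reagents that add atoms: none
Why: Propargylic alkylation: the lithiated silylpropyne should attack the primary allylic bromide by SN2 through its CH2 terminus (the silyl group disfavours the allenyl mode), forming the C12–C13 bond without touching the E,E-alkenes.

Step 2
Reactants: 4 trimethyl[(5E,9E)-6,10,14-trimethylpentadeca-5,9,13-trien-1-yn-1-yl]silane
Product: 5 (5E,9E)-6,10,14-trimethylpentadeca-5,9,13-trien-1-yne
Conditions: K2CO3 (cat.), MeOH–THF, rt
Reagents that add atoms: none
Why: Protodesilylation of an alkynylsilane by catalytic methoxide is selective for the C(sp)–Si bond and should leave the skipped triene untouched.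

Step 3
Reactants: 5 (5E,9E)-6,10,14-trimethylpentadeca-5,9,13-trien-1-yne; 6 oxirane
Product: 8 (7E,11E)-8,12,16-trimethylheptadeca-7,11,15-trien-3-yn-1-ol, via lithium acetylide 7 (not isolated)
Conditions: n-BuLi, THF, −78 °C; BF3·OEt2, then 6, −78 °C; aq NH4Cl
Reagents that add atoms: none
Why: Yamaguchi–Hirao alkynylation: the lithium acetylide activated by BF3 should open oxirane at low temperature to the homopropargylic alcohol, fixing the C14≡C15–C16–C17 connectivity.

Step 4
Reactants: 8 (7E,11E)-8,12,16-trimethylheptadeca-7,11,15-trien-3-yn-1-ol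
Product: 9 (7E,11E)-8,12,16-trimethylheptadeca-7,11,15-trien-3-ynal
Conditions: Dess–Martin periodinane, NaHCO3, CH2Cl2, 0 °C; used crude at once
Reagents that add atoms: none
Why: Dess–Martin oxidation under bicarbonate buffer is a neutral, non-enolising way to the β,γ-alkynyl aldehyde, which is taken on crude because base or silica would shift it to the allenal.

Step 5
Reactants: 10 (S)-4-benzyloxazolidin-2-one; 11 methyl 4-chloro-4-oxobutanoate
Product: 13 (S)-4-benzyl-3-(4-methoxy-4-oxobutanoyl)oxazolidin-2-one, via lithium oxazolidinide 12 (not isolated)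
Conditions: n-BuLi, THF, −78 °C; then 11, −78 → 0 °C
Reagents that add atoms: none
Why: N-Acylation of the lithium oxazolidinide by the acid chloride is the standard entry to Evans imides and should be faster than any attack on the methyl ester.

Step 6
Reactants: 13 (S)-4-benzyl-3-(4-methoxy-4-oxobutanoyl)oxazolidin-2-one; 9 (7E,11E)-8,12,16-trimethylheptadeca-7,11,15-trien-3-ynal
Product: 15 methyl (3S,4R,10E,14E)-3-{[(4S)-4-benzyl-2-oxooxazolidin-3-yl]carbonyl}-4-hydroxy-11,15,19-trimethylicosa-10,14,18-trien-6-ynoate, via dibutylboron Z-enolate 14 (not isolated)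
Conditions: 13, Bu2BOTf, i-Pr2NEt, CH2Cl2, −78 → 0 °C; then 9, −78 → 0 °C; pH 7 buffer, MeOH, H2O2, 0 °C; used crude
Reagents that add atoms: none
Why: Evans syn-aldol: the Z(O)-boron enolate of the (S)-benzyl imide should react through a closed chair (Zimmerman–Traxler) transition state on the face away from the benzyl group, setting C18 (S) and C17 (R) together, with the aldehyde added cold to preformed enolate so that it is consumed before base can isomerise it; any adduct that closes O17 onto the methyl ester converges in step 7.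

Step 7
Reactants: 15 methyl (3S,4R,10E,14E)-3-{[(4S)-4-benzyl-2-oxooxazolidin-3-yl]carbonyl}-4-hydroxy-11,15,19-trimethylicosa-10,14,18-trien-6-ynoate
Product: 17 diallyl (2S)-2-[(1R,7E,11E)-1-hydroxy-8,12,16-trimethylheptadeca-7,11,15-trien-3-yn-1-yl]butanedioate, via dilithium hydroxy dicarboxylate 16 (not isolated)
Conditions: LiOH, 30% H2O2, THF–H2O, 0 °C → rt; Na2SO3; EtOAc wash (recovers 10); CO2 to pH 8–9, freeze-dry; allyl bromide, Bu4NBr (cat.), DMF, rt; neutral work-up, used at once
Reagents that add atoms: lithium hydroxide [Li+].[OH-]; hydrogen peroxide OO; allyl bromide C=CCBr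
Why: Hydroperoxide should cleave the exocyclic imide carbonyl selectively (standard auxiliary removal) and hydroxide saponify the C20 methyl ester or its lactone, after which the never-acidified dicarboxylate is O-alkylated by allyl bromide (carboxylate SN2), so the γ-hydroxy acid to lactone collapse is avoided and neither stereocentre is touched.

Step 8
Reactants: 17 diallyl (2S)-2-[(1R,7E,11E)-1-hydroxy-8,12,16-trimethylheptadeca-7,11,15-trien-3-yn-1-yl]butanedioate; 18 chlorodiisopropylsilane
Product: 19 diallyl (2S)-2-[(1R,7E,11E)-1-[(diisopropylsilyl)oxy]-8,12,16-trimethylheptadeca-7,11,15-trien-3-yn-1-yl]butanedioate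
Conditions: imidazole, CH2Cl2, 0 °C, 30 min
Reagents that add atoms: none
Why: Silylation of the secondary alcohol with a chlorohydrosilane and imidazole is fast at 0 °C and should outrun closure of O17 onto the C20 allyl ester, while the Si–H bond survives the non-nucleophilic conditions.

Step 9
Reactants: 19 diallyl (2S)-2-[(1R,7E,11E)-1-[(diisopropylsilyl)oxy]-8,12,16-trimethylheptadeca-7,11,15-trien-3-yn-1-yl]butanedioate; 20 carbon monoxide
Product: 21 diallyl (2S)-2-{(3Z,5R)-2,2-diisopropyl-3-[(5E,9E)-6,10,14-trimethyl-1-oxopentadeca-5,9,13-trien-2-ylidene]-1,2-oxasilolan-5-yl}butanedioate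
Conditions: Rh(acac)(CO)2 (2 mol %), CO (30 bar), toluene, 65 °C
Reagents that add atoms: none
Why: Rhodium should insert into the Si–H bond of 19, the silyl–rhodium species add syn across the tethered alkyne with silicon bonding to the proximal C15, carbon monoxide insert into the resulting C14–Rh bond and reductive elimination with hydride release the aldehyde. The closest known reaction is the rhodium-catalysed intramolecular silylformylation of homopropargylic hydrosilyl ethers, a class that includes internal alkynes and dialkylsilyl tethers. The single ring formed, the 1,2-oxasilolane O17–Si–C15–C16–C17, closes in the 5-exo-dig mode. No stereocentre is created; the alkene geometry (Si and CHO cis, hence C13 and C16 cis) follows from the syn addition, and C17 and C18 are spectators. The step needs formyl at C14 rather than C15, syn addition, and chemoselectivity over plain hydrosilylation and over the other C=C bonds: the five-membered tether should enforce the first two, CO pressure the third, and trisubstituted and allyl-ester olefins are not expected to insert under hydrogen-free conditions.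

Step 10
Reactants: 21 diallyl (2S)-2-{(3Z,5R)-2,2-diisopropyl-3-[(5E,9E)-6,10,14-trimethyl-1-oxopentadeca-5,9,13-trien-2-ylidene]-1,2-oxasilolan-5-yl}butanedioate
Product: 22 (2S)-2-{(3Z,5R)-2,2-diisopropyl-3-[(5E,9E)-6,10,14-trimethyl-1-oxopentadeca-5,9,13-trien-2-ylidene]-1,2-oxasilolan-5-yl}butanedioic acid
Conditions: Pd(PPh3)4 (5 mol %), sodium p-toluenesulfinate, THF–MeOH, rt; pH 4 buffer
Reagents that add atoms: none
Why: Tsuji–Trost deallylation: Pd(0) should ionise both allyl esters and the sulfinate trap the π-allyl irreversibly at neutral pH, sparing the acid-sensitive triene, the enolisable enal, the C18 centre and the oxasilolane that still keeps O17 from lactonising.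

Step 11
Reactants: 22 (2S)-2-{(3Z,5R)-2,2-diisopropyl-3-[(5E,9E)-6,10,14-trimethyl-1-oxopentadeca-5,9,13-trien-2-ylidene]-1,2-oxasilolan-5-yl}butanedioic acid
Product: 25 (2S)-2-[(1R,3E,7E,11E)-4-formyl-8,12,16-trimethyl-1-[(triethylsilyl)oxy]heptadeca-3,7,11,15-tetraen-1-yl]butanedioic acid, via bis(tetrabutylammonium) hydroxy dicarboxylate 23 (not isolated), via tris(triethylsilyl) derivative 24 (not isolated)
Conditions: TBAF, THF, rt; evaporate; TESCl, imidazole, DMF, 0 °C → rt; K2CO3, MeOH–H2O, 0 °C; pH 5 buffer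
Reagents that add atoms: chlorotriethylsilane CC[Si](Cl)(CC)CC
Why: Fluoride should open the strained oxasilolane and replace silicon on C15 by hydrogen with retention (fluoride-promoted protodesilylation of an alkenyl siloxane), revealing the (E)-enal while both carboxyls are anions that cannot acylate O17; exhaustive triethylsilylation and mild hydrolysis of the two labile silyl esters then leave O17 as a TES ether.

Step 12
Reactants: 25 (2S)-2-[(1R,3E,7E,11E)-4-formyl-8,12,16-trimethyl-1-[(triethylsilyl)oxy]heptadeca-3,7,11,15-tetraen-1-yl]butanedioic acid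
Product: 26 (3S)-3-[(1R,3E,7E,11E)-4-formyl-8,12,16-trimethyl-1-[(triethylsilyl)oxy]heptadeca-3,7,11,15-tetraen-1-yl]oxolane-2,5-dione
Conditions: DCC, CH2Cl2, 0 °C → rt; filter
Reagents that add atoms: none
Why: Carbodiimide dehydration of a 1,4-diacid should give the five-membered cyclic anhydride under neutral conditions, the TES ether keeping O17 from competing for the activated C20 carboxyl.

Step 13
Reactants: 26 (3S)-3-[(1R,3E,7E,11E)-4-formyl-8,12,16-trimethyl-1-[(triethylsilyl)oxy]heptadeca-3,7,11,15-tetraen-1-yl]oxolane-2,5-dione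
Product: 27 target
Conditions: HF·pyridine, THF, 0 °C, short; cold pH 7 buffer–EtOAc, rapid work-up
Reagents that add atoms: none
Why: Acidic fluoride should cleave the triethylsilyl ether by Si–O fluorinolysis at 0 °C without the basic or nucleophilic species that would open the anhydride or catalyse O17-to-C20 acyl transfer, and neither stereocentre nor the enal is affected.

Compound list
1 | (2E,6E)-farnesyl bromide | CC(C)=CCC/C(C)=C/CC/C(C)=C/CBr | starting material
2 | 1-(trimethylsilyl)propyne | CC#C[Si](C)(C)C | starting material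
3 | [3-(trimethylsilyl)prop-2-yn-1-yl]lithium | [Li]CC#C[Si](C)(C)C | intermediate (not isolated)
4 | trimethyl[(5E,9E)-6,10,14-trimethylpentadeca-5,9,13-trien-1-yn-1-yl]silane | CC(C)=CCC/C(C)=C/CC/C(C)=C/CCC#C[Si](C)(C)C | intermediate
5 | (5E,9E)-6,10,14-trimethylpentadeca-5,9,13-trien-1-yne | CC(C)=CCC/C(C)=C/CC/C(C)=C/CCC#C | intermediate
6 | oxirane | C1CO1 | starting material
7 | lithium (5E,9E)-6,10,14-trimethylpentadeca-5,9,13-trien-1-yn-1-ide | CC(C)=CCC/C(C)=C/CC/C(C)=C/CCC#C[Li] | intermediate (not isolated)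
8 | (7E,11E)-8,12,16-trimethylheptadeca-7,11,15-trien-3-yn-1-ol | CC(C)=CCC/C(C)=C/CC/C(C)=C/CCC#CCCO | intermediate
9 | (7E,11E)-8,12,16-trimethylheptadeca-7,11,15-trien-3-ynal | CC(C)=CCC/C(C)=C/CC/C(C)=C/CCC#CCC=O | intermediate
10 | (S)-4-benzyloxazolidin-2-one | O=C1OC[C@H](Cc2ccccc2)N1 | starting material
11 | methyl 4-chloro-4-oxobutanoate | COC(=O)CCC(=O)Cl | starting material
12 | lithium (S)-4-benzyl-2-oxooxazolidin-3-ide | [Li]N1[C@@H](Cc2ccccc2)COC1=O | intermediate (not isolated)
13 | (S)-4-benzyl-3-(4-methoxy-4-oxobutanoyl)oxazolidin-2-one | COC(=O)CCC(=O)N1[C@@H](Cc2ccccc2)COC1=O | intermediate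
14 | (S)-4-benzyl-3-[(Z)-1-[(dibutylboranyl)oxy]-4-methoxy-4-oxobut-1-en-1-yl]oxazolidin-2-one | COC(=O)C/C=C(\OB(CCCC)CCCC)N1[C@@H](Cc2ccccc2)COC1=O | intermediate (not isolated)
15 | methyl (3S,4R,10E,14E)-3-{[(4S)-4-benzyl-2-oxooxazolidin-3-yl]carbonyl}-4-hydroxy-11,15,19-trimethylicosa-10,14,18-trien-6-ynoate | CC(C)=CCC/C(C)=C/CC/C(C)=C/CCC#CC[C@@H](O)[C@H](CC(=O)OC)C(=O)N1[C@@H](Cc2ccccc2)COC1=O | intermediate
16 | dilithium (2S)-2-[(1R,7E,11E)-1-hydroxy-8,12,16-trimethylheptadeca-7,11,15-trien-3-yn-1-yl]butanedioate | CC(C)=CCC/C(C)=C/CC/C(C)=C/CCC#CC[C@@H](O)[C@H](CC(=O)[O-])C(=O)[O-].[Li+].[Li+] | intermediate (not isolated)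
17 | diallyl (2S)-2-[(1R,7E,11E)-1-hydroxy-8,12,16-trimethylheptadeca-7,11,15-trien-3-yn-1-yl]butanedioate | CC(C)=CCC/C(C)=C/CC/C(C)=C/CCC#CC[C@@H](O)[C@H](CC(=O)OCC=C)C(=O)OCC=C | intermediate
18 | chlorodiisopropylsilane | CC(C)[SiH](Cl)C(C)C | starting material
19 | diallyl (2S)-2-[(1R,7E,11E)-1-[(diisopropylsilyl)oxy]-8,12,16-trimethylheptadeca-7,11,15-trien-3-yn-1-yl]butanedioate | CC(C)=CCC/C(C)=C/CC/C(C)=C/CCC#CC[C@@H](O[SiH](C(C)C)C(C)C)[C@H](CC(=O)OCC=C)C(=O)OCC=C | intermediate
20 | carbon monoxide | [C-]#[O+] | starting material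
21 | diallyl (2S)-2-{(3Z,5R)-2,2-diisopropyl-3-[(5E,9E)-6,10,14-trimethyl-1-oxopentadeca-5,9,13-trien-2-ylidene]-1,2-oxasilolan-5-yl}butanedioate | CC(C)=CCC/C(C)=C/CC/C(C)=C/CC/C(C=O)=C1\C[C@H]([C@H](CC(=O)OCC=C)C(=O)OCC=C)O[Si]1(C(C)C)C(C)C | intermediate
22 | (2S)-2-{(3Z,5R)-2,2-diisopropyl-3-[(5E,9E)-6,10,14-trimethyl-1-oxopentadeca-5,9,13-trien-2-ylidene]-1,2-oxasilolan-5-yl}butanedioic acid | CC(C)=CCC/C(C)=C/CC/C(C)=C/CC/C(C=O)=C1\C[C@H]([C@H](CC(=O)O)C(=O)O)O[Si]1(C(C)C)C(C)C | intermediate
23 | bis(tetrabutylammonium) (2S)-2-[(1R,3E,7E,11E)-4-formyl-1-hydroxy-8,12,16-trimethylheptadeca-3,7,11,15-tetraen-1-yl]butanedioate | CCCC[N+](CCCC)(CCCC)CCCC.CCCC[N+](CCCC)(CCCC)CCCC.CC(C)=CCC/C(C)=C/CC/C(C)=C/CC/C(C=O)=C\C[C@@H](O)[C@H](CC(=O)[O-])C(=O)[O-] | intermediate (not isolated)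
24 | bis(triethylsilyl) (2S)-2-[(1R,3E,7E,11E)-4-formyl-8,12,16-trimethyl-1-[(triethylsilyl)oxy]heptadeca-3,7,11,15-tetraen-1-yl]butanedioate | CC(C)=CCC/C(C)=C/CC/C(C)=C/CC/C(C=O)=C\C[C@@H](O[Si](CC)(CC)CC)[C@H](CC(=O)O[Si](CC)(CC)CC)C(=O)O[Si](CC)(CC)CC | intermediate (not isolated)
25 | (2S)-2-[(1R,3E,7E,11E)-4-formyl-8,12,16-trimethyl-1-[(triethylsilyl)oxy]heptadeca-3,7,11,15-tetraen-1-yl]butanedioic acid | CC(C)=CCC/C(C)=C/CC/C(C)=C/CC/C(C=O)=C\C[C@@H](O[Si](CC)(CC)CC)[C@H](CC(=O)O)C(=O)O | intermediate
26 | (3S)-3-[(1R,3E,7E,11E)-4-formyl-8,12,16-trimethyl-1-[(triethylsilyl)oxy]heptadeca-3,7,11,15-tetraen-1-yl]oxolane-2,5-dione | CC(C)=CCC/C(C)=C/CC/C(C)=C/CC/C(C=O)=C\C[C@@H](O[Si](CC)(CC)CC)[C@@H]1CC(=O)OC1=O | intermediate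
27 | (3S)-3-[(1R,3E,7E,11E)-4-formyl-1-hydroxy-8,12,16-trimethylheptadeca-3,7,11,15-tetraen-1-yl]oxolane-2,5-dione | CC(C)=CCC/C(C)=C/CC/C(C)=C/CC/C(C=O)=C\C[C@@H](O)[C@@H]1CC(=O)OC1=O | target

Total step count: 13. Longest linear sequence: 12 (steps 1–4 and 6–13; step 5 is the side branch).

Steps most likely to fail

Step 9. The rhodium hydride and silyl species may be diverted by the two allyl-ester olefins (double-bond migration to propenyl esters, allylic C–O insertion), so that 19 is consumed before carbon monoxide is taken up at C14. The fallback removes the extra olefins and changes the unmasking chemistry. It sets out from dilithium salt 16, which is alkylated with iodomethane in DMF to dimethyl (2S)-2-[(1R,7E,11E)-1-hydroxy-8,12,16-trimethylheptadeca-7,11,15-trien-3-yn-1-yl]butanedioate F1. This is silylated at once with 18 and imidazole to the hydrosilyl ether F2, and the same Rh/CO silylformylation is run on this olefin-free ester set to give the dimethyl oxasilolane aldehyde F3. Both methyl esters are then cleaved with trimethyltin hydroxide (1,2-dichloroethane, 80 °C), which comes back to the route at diacid 22.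

Step 6. The β,γ-alkynyl aldehyde 9 may undergo amine-promoted prototropic shift to the allenal (and on to the dienal) or self-condense faster than the boron enolate captures it, so that little aldol adduct forms. The fallback makes the C16–C15 bond by epoxide opening and takes both stereocentres from a chiral-pool butenolide. It sets out from alkyne 5 (as acetylide 7) and purchased (S)-5-(hydroxymethyl)furan-2(5H)-one F4. F4 is silylated (TBDPSCl, imidazole) to the silyl ether F5. A vinyl cuprate (vinylMgBr, CuBr·SMe2, TMSCl, THF, −78 °C) should add trans to the C5 substituent to give the vinyl lactone F6. RuCl3/NaIO4 cleaves the vinyl group to the lactone acid F7, TMSCHN2 gives the methyl ester F8, HF·pyridine frees the hydroxymethyl lactone F9, and TsCl/pyridine gives the tosylate F10. NaOMe in MeOH at 0 °C opens the lactone and the liberated alkoxide displaces the tosylate, giving dimethyl (2S)-2-[(2S)-oxiran-2-yl]butanedioate F11. Acetylide 7 with BF3·OEt2 (THF, −78 °C) opens F11 at the terminal carbon C16; the hydroxy diester formed first (identical with F1) is left to close to the alkynyl lactone ester F12. LiOH in aqueous THF then opens lactone and ester to dilithium salt 16, where the route is rejoined at the allylation of step 7.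

Step 13. Once O17 is unmasked, the hydroxyl may be acylated intramolecularly by the C20 carbonyl under pyridine or fluoride catalysis (anhydride to γ-lactone acid), or the anhydride may hydrolyse during work-up. The fallback closes the anhydride last on the unprotected hydroxy dicarboxylate, so that no deprotection follows ring closure. It sets out from salt 23 (made from 22 with two equivalents of TBAF and dried azeotropically) and adds one equivalent of trifluoroacetic anhydride in CH2Cl2 at −78 °C. The mixed anhydride formed at one carboxylate should be captured by the neighbouring carboxylate far faster than by the neutral O17–H, giving 27 directly. This fallback makes no new compound (F0).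

Further compounds
F1 | step 9 | dimethyl (2S)-2-[(1R,7E,11E)-1-hydroxy-8,12,16-trimethylheptadeca-7,11,15-trien-3-yn-1-yl]butanedioate | CC(C)=CCC/C(C)=C/CC/C(C)=C/CCC#CC[C@@H](O)[C@H](CC(=O)OC)C(=O)OC
F2 | step 9 | dimethyl (2S)-2-[(1R,7E,11E)-1-[(diisopropylsilyl)oxy]-8,12,16-trimethylheptadeca-7,11,15-trien-3-yn-1-yl]butanedioate | CC(C)=CCC/C(C)=C/CC/C(C)=C/CCC#CC[C@@H](O[SiH](C(C)C)C(C)C)[C@H](CC(=O)OC)C(=O)OC
F3 | step 9 | dimethyl (2S)-2-{(3Z,5R)-2,2-diisopropyl-3-[(5E,9E)-6,10,14-trimethyl-1-oxopentadeca-5,9,13-trien-2-ylidene]-1,2-oxasilolan-5-yl}butanedioate | CC(C)=CCC/C(C)=C/CC/C(C)=C/CC/C(C=O)=C1\C[C@H]([C@H](CC(=O)OC)C(=O)OC)O[Si]1(C(C)C)C(C)C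
F4 | step 6 | (S)-5-(hydroxymethyl)furan-2(5H)-one (purchased) | OC[C@H]1OC(=O)C=C1
F5 | step 6 | (S)-5-{[(tert-butyldiphenylsilyl)oxy]methyl}furan-2(5H)-one | CC(C)(C)[Si](OC[C@H]1OC(=O)C=C1)(c1ccccc1)c1ccccc1
F6 | step 6 | (4R,5S)-5-{[(tert-butyldiphenylsilyl)oxy]methyl}-4-vinyldihydrofuran-2(3H)-one | CC(C)(C)[Si](OC[C@H]1OC(=O)C[C@@H]1C=C)(c1ccccc1)c1ccccc1
F7 | step 6 | (2S,3S)-2-{[(tert-butyldiphenylsilyl)oxy]methyl}-5-oxotetrahydrofuran-3-carboxylic acid | CC(C)(C)[Si](OC[C@H]1OC(=O)C[C@@H]1C(=O)O)(c1ccccc1)c1ccccc1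
F8 | step 6 | methyl (2S,3S)-2-{[(tert-butyldiphenylsilyl)oxy]methyl}-5-oxotetrahydrofuran-3-carboxylate | CC(C)(C)[Si](OC[C@H]1OC(=O)C[C@@H]1C(=O)OC)(c1ccccc1)c1ccccc1
F9 | step 6 | methyl (2S,3S)-2-(hydroxymethyl)-5-oxotetrahydrofuran-3-carboxylate | OC[C@H]1OC(=O)C[C@@H]1C(=O)OC
F10 | step 6 | methyl (2S,3S)-5-oxo-2-[(tosyloxy)methyl]tetrahydrofuran-3-carboxylate | Cc1ccc(cc1)S(=O)(=O)OC[C@H]1OC(=O)C[C@@H]1C(=O)OC
F11 | step 6 | dimethyl (2S)-2-[(2S)-oxiran-2-yl]butanedioate | COC(=O)C[C@@H]([C@H]1CO1)C(=O)OC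
F12 | step 6 | methyl (2R,3S)-5-oxo-2-[(6E,10E)-7,11,15-trimethylhexadeca-6,10,14-trien-2-yn-1-yl]tetrahydrofuran-3-carboxylate | CC(C)=CCC/C(C)=C/CC/C(C)=C/CCC#CC[C@H]1OC(=O)C[C@@H]1C(=O)OC
F0 | step 13 | none | none
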